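**Assumption:** the target SMILES has no stereocentre and no stereogenic double bond, so the compound is achiral and no enantiocontrol is needed; the E-alkene of 8 and 11 is the only stereo-element on the route and is erased in step 5.

**Retrosynthetic overview**
1. Target ⇒ triphenol lacking the ring-A hydroxyl: the last bond made is the aryl C–O bond at C5 of the 3-methoxyphenethyl ring, the only C–H in the molecule with no ortho substituent.
2. Triphenol ⇒ tris-benzyl ether stilbene (one hydrogenation: C=C saturation and three O-debenzylations).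
3. ⇒ two aryl–CH2 bonds by twofold Negishi coupling of a 2,6-dibromostilbene with 4-(benzyloxy)benzylzinc chloride.
4. ⇒ C=C by Horner–Wadsworth–Emmons olefination of 3-(benzyloxy)-2,6-dibromobenzaldehyde with diethyl (3-methoxybenzyl)phosphonate; aldehyde ⇒ lithiation/formylation of O-benzyl-2,4-dibromophenol between the two bromines.
5. No ring is constructed; all four benzene rings are bought. Order of assembly: central ring → anisole ring → two phenol rings → last oxygen.

**Route**

Step 1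
Reactants: 1 2,4-dibromophenol
Product: 2 1-(benzyloxy)-2,4-dibromobenzene
Conditions: BnBr (1.1 equiv), K2CO3 (1.5 equiv), acetone, reflux
Reagents that add atoms: benzyl bromide, BrCc1ccccc1
Why: Williamson etherification of an acidic phenoxide; the benzyl ether survives LDA, KOtBu and Pd/organozinc and is removed in step 5.

Step 2
Reactants: 2 1-(benzyloxy)-2,4-dibromobenzene
Product: 5 3-(benzyloxy)-2,6-dibromobenzaldehyde, via [3-(benzyloxy)-2,6-dibromophenyl]lithium 3 (not isolated), via lithium [3-(benzyloxy)-2,6-dibromophenyl](dimethylamino)methanolate 4 (not isolated)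
Conditions: LDA (1.1 equiv), THF, −78 °C, 1 h; DMF (2 equiv), −78 → −20 °C; 1 M HCl
Reagents that add atoms: N,N-dimethylformamide, CN(C)C=O
Why: Deprotonative lithiation at the C–H flanked by two C–Br bonds (the most acidic site; LDA neither exchanges bromine nor metalates next to the ether) followed by formylation, held at −78 °C so that the aryllithium does not lose LiBr.

Step 3
Reactants: 5 3-(benzyloxy)-2,6-dibromobenzaldehyde; 6 diethyl (3-methoxybenzyl)phosphonate
Product: 8 1-(benzyloxy)-2,4-dibromo-3-[(E)-2-(3-methoxyphenyl)ethenyl]benzene, via potassium (diethoxyphosphoryl)(3-methoxyphenyl)methanide 7 (not isolated)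
Conditions: KOtBu (1.3 equiv), THF, 0 °C → rt
Reagents that add atoms: none
Why: Horner–Wadsworth–Emmons olefination of a non-enolisable aldehyde with a semi-stabilised benzylphosphonate anion gives the E-stilbene under thermodynamic control; any Z isomer converges in step 5.

Step 4
Reactants: 8 1-(benzyloxy)-2,4-dibromo-3-[(E)-2-(3-methoxyphenyl)ethenyl]benzene; 9 4-(benzyloxy)benzyl chloride (3 equiv)
Product: 11 1-(benzyloxy)-2,4-bis[4-(benzyloxy)benzyl]-3-[(E)-2-(3-methoxyphenyl)ethenyl]benzene, via [4-(benzyloxy)benzyl]zinc chloride 10 (not isolated)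
Conditions: 9, Zn dust, LiCl, THF, 25 °C; then 8, Pd(OAc)2 (3 mol %), SPhos (6 mol %), THF, 50 °C
Reagents that add atoms: none
Why: Twofold Negishi sp2–sp3 coupling; LiCl-assisted zinc insertion gives the benzylic zinc chloride with little Wurtz coupling, and Pd/SPhos couples ortho,ortho′-flanked aryl bromides while ethers and the stilbene stay inert.

Step 5
Reactants: 11 1-(benzyloxy)-2,4-bis[4-(benzyloxy)benzyl]-3-[(E)-2-(3-methoxyphenyl)ethenyl]benzene
Product: 12 2,4-bis(4-hydroxybenzyl)-3-[2-(3-methoxyphenyl)ethyl]phenol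
Conditions: H2 (3 bar), 10 % Pd/C, THF–MeOH, rt
Reagents that add atoms: none
Why: Heterogeneous hydrogenation saturates the stilbene and hydrogenolyses the three O–benzyl bonds in one operation; the aryl methyl ether and the diarylmethane C–C bonds are untouched.

Step 6
Reactants: 12 2,4-bis(4-hydroxybenzyl)-3-[2-(3-methoxyphenyl)ethyl]phenol
Product: 15 3-[2-(3-hydroxy-5-methoxyphenyl)ethyl]-2,4-bis(4-hydroxybenzyl)phenol, via 1-[(triethylsilyl)oxy]-2,4-bis{4-[(triethylsilyl)oxy]benzyl}-3-[2-(3-methoxyphenyl)ethyl]benzene 13 (not isolated), via 2-{3-[2-(2,6-bis{4-[(triethylsilyl)oxy]benzyl}-3-[(triethylsilyl)oxy]phenyl)ethyl]-5-methoxyphenyl}-4,4,5,5-tetramethyl-1,3,2-dioxaborolane 14 (not isolated)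
Conditions: Et3SiH (3.3 equiv), [Ir(cod)OMe]2 (2 mol %), THF, 60 °C (−H2), evaporate; dtbpy (4 mol %), B2pin2 (0.6 equiv), THF, 80 °C; then 3 M NaOH, 30 % H2O2, 0 °C → rt; 1 M HCl to pH 5
Reagents that add atoms: hydrogen peroxide, OO
Why: Proposed new method: a "silyl-shielded" late-stage C–H hydroxylation of a free polyphenol in one flask, in which the Ir(I) precatalyst first couples the three ArO–H bonds with Et3SiH (H2 loss) to O–SiEt3 groups that carry neither Si–H nor O–B (so neither silyl-directed nor O-boryl-directed ortho borylation can operate) and that flank every C–H of the three phenol rings, after which the Ir(III) tris(boryl)/dtbpy species can reach only the one C–H with no ortho substituent (C5 of the 3-methoxyphenethyl ring), and alkaline H2O2 then turns C–B into C–O by 1,2-aryl shift while hydrolysing the silyl ethers; the closest known reaction types are the one-pot Ir-catalysed meta C–H borylation/oxidation of 3-substituted anisoles and the Ir-catalysed dehydrogenative O-silylation of phenols used to direct ortho borylation, which have not been combined in this non-directing sense or run on an unprotected polyphenol.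

**Compound list**
1 | 2,4-dibromophenol | Oc1ccc(Br)cc1Br | starting material
2 | 1-(benzyloxy)-2,4-dibromobenzene | Brc1ccc(OCc2ccccc2)c(Br)c1 | intermediate
3 | [3-(benzyloxy)-2,6-dibromophenyl]lithium (not isolated) | [Li]c1c(Br)ccc(OCc2ccccc2)c1Br | intermediate
4 | lithium [3-(benzyloxy)-2,6-dibromophenyl](dimethylamino)methanolate (racemic, transient, not isolated) | [Li]OC(N(C)C)c1c(Br)ccc(OCc2ccccc2)c1Br | intermediate
5 | 3-(benzyloxy)-2,6-dibromobenzaldehyde | O=Cc1c(Br)ccc(OCc2ccccc2)c1Br | intermediate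
6 | diethyl (3-methoxybenzyl)phosphonate | CCOP(=O)(Cc1cccc(OC)c1)OCC | starting material
7 | potassium (diethoxyphosphoryl)(3-methoxyphenyl)methanide (not isolated) | [K+].CCOP(=O)([CH-]c1cccc(OC)c1)OCC | intermediate
8 | 1-(benzyloxy)-2,4-dibromo-3-[(E)-2-(3-methoxyphenyl)ethenyl]benzene | COc1cccc(/C=C/c2c(Br)ccc(OCc3ccccc3)c2Br)c1 | intermediate
9 | 4-(benzyloxy)benzyl chloride | ClCc1ccc(OCc2ccccc2)cc1 | starting material
10 | [4-(benzyloxy)benzyl]zinc chloride (not isolated) | Cl[Zn]Cc1ccc(OCc2ccccc2)cc1 | intermediate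
11 | 1-(benzyloxy)-2,4-bis[4-(benzyloxy)benzyl]-3-[(E)-2-(3-methoxyphenyl)ethenyl]benzene | COc1cccc(/C=C/c2c(Cc3ccc(OCc4ccccc4)cc3)ccc(OCc3ccccc3)c2Cc2ccc(OCc3ccccc3)cc2)c1 | intermediate
12 | 2,4-bis(4-hydroxybenzyl)-3-[2-(3-methoxyphenyl)ethyl]phenol | COc1cccc(CCc2c(Cc3ccc(O)cc3)ccc(O)c2Cc2ccc(O)cc2)c1 | intermediate
13 | 1-[(triethylsilyl)oxy]-2,4-bis{4-[(triethylsilyl)oxy]benzyl}-3-[2-(3-methoxyphenyl)ethyl]benzene (not isolated) | COc1cccc(CCc2c(Cc3ccc(O[Si](CC)(CC)CC)cc3)ccc(O[Si](CC)(CC)CC)c2Cc2ccc(O[Si](CC)(CC)CC)cc2)c1 | intermediate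
14 | 2-{3-[2-(2,6-bis{4-[(triethylsilyl)oxy]benzyl}-3-[(triethylsilyl)oxy]phenyl)ethyl]-5-methoxyphenyl}-4,4,5,5-tetramethyl-1,3,2-dioxaborolane (not isolated) | COc1cc(B2OC(C)(C)C(C)(C)O2)cc(CCc2c(Cc3ccc(O[Si](CC)(CC)CC)cc3)ccc(O[Si](CC)(CC)CC)c2Cc2ccc(O[Si](CC)(CC)CC)cc2)c1 | intermediate
15 | 3-[2-(3-hydroxy-5-methoxyphenyl)ethyl]-2,4-bis(4-hydroxybenzyl)phenol (achiral) | COc1cc(O)cc(CCc2c(Cc3ccc(O)cc3)ccc(O)c2Cc2ccc(O)cc2)c1 | target

**Step count:** 6 steps in total; longest linear sequence 6 (1 → 2 → 5 → 8 → 11 → 12 → 15).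

**Steps most likely to fail**

1. Step 6 (the proposed new step). Incomplete O-silylation would leave ArOH that becomes ArO–Bpin, which is known to steer borylation ortho, and the polyphenol could also suffer under alkaline peroxide. The fallback uses only known chemistry, sets out from 12 and returns at 15. It replaces the one-flask traceless shield by a conventional isolated protecting-group sequence. 12 is silylated (TBSCl, imidazole, DMF) to 1-[(tert-butyldimethylsilyl)oxy]-2,4-bis{4-[(tert-butyldimethylsilyl)oxy]benzyl}-3-[2-(3-methoxyphenyl)ethyl]benzene F1. This is purified and submitted to the established Ir/dtbpy C–H borylation with B2pin2, giving the 5-boryl pinacol ester F2. F2 is oxidised with aqueous Oxone in acetone to the tris-TBS-protected 3-hydroxy-5-methoxy compound F3, and TBAF in THF releases 15.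

2. Step 4. The C2–Br between the benzyloxy and styryl groups is doubly ortho-flanked, so mono-coupling, hydrodebromination or benzylzinc homocoupling may dominate. The fallback sets out from 8 and returns at 11, with the polarity of the coupling inverted. 8 is converted by Miyaura borylation (B2pin2, KOAc, Pd/XPhos, dioxane, 90 °C) into the bis(pinacol boronate) 2,2′-{4-(benzyloxy)-2-[(E)-2-(3-methoxyphenyl)ethenyl]-1,3-phenylene}bis(4,4,5,5-tetramethyl-1,3,2-dioxaborolane) F4. F4 is coupled with the benzylic chloride 9 as electrophile (Suzuki–Miyaura, Pd(OAc)2/SPhos, K3PO4, toluene–water, 80 °C) to give 11.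

3. Step 2. Aryllithium 3 eliminates LiBr to an aryne on any temperature excursion, and the hindered aldehyde may be recovered poorly. The fallback sets out from 2 and returns at 12, using a room-temperature arylzinc species and an alkyne instead of aldehyde/olefination. 2 is deprotonated with the TMP-zincate Li[t-Bu2Zn(TMP)] (THF, 0 °C → rt) to lithium [3-(benzyloxy)-2,6-dibromophenyl]di-tert-butylzincate F5, which does not expel bromide. Iodinolysis (I2, 3.3 equiv) gives 1-(benzyloxy)-2,4-dibromo-3-iodobenzene F6. Sonogashira coupling at the C–I bond with commercial 1-ethynyl-3-methoxybenzene (PdCl2(PPh3)2, CuI, Et3N, rt) gives 1-(benzyloxy)-2,4-dibromo-3-[(3-methoxyphenyl)ethynyl]benzene F7. The step-4 Negishi conditions turn F7 into 1-(benzyloxy)-2,4-bis[4-(benzyloxy)benzyl]-3-[(3-methoxyphenyl)ethynyl]benzene F8, and the step-5 hydrogenation reduces the alkyne and removes the benzyl groups to give 12.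

**Further compounds**
F1 | step 6 | 1-[(tert-butyldimethylsilyl)oxy]-2,4-bis{4-[(tert-butyldimethylsilyl)oxy]benzyl}-3-[2-(3-methoxyphenyl)ethyl]benzene | COc1cccc(CCc2c(Cc3ccc(O[Si](C)(C)C(C)(C)C)cc3)ccc(O[Si](C)(C)C(C)(C)C)c2Cc2ccc(O[Si](C)(C)C(C)(C)C)cc2)c1
F2 | step 6 | 2-{3-[2-(2,6-bis{4-[(tert-butyldimethylsilyl)oxy]benzyl}-3-[(tert-butyldimethylsilyl)oxy]phenyl)ethyl]-5-methoxyphenyl}-4,4,5,5-tetramethyl-1,3,2-dioxaborolane | COc1cc(B2OC(C)(C)C(C)(C)O2)cc(CCc2c(Cc3ccc(O[Si](C)(C)C(C)(C)C)cc3)ccc(O[Si](C)(C)C(C)(C)C)c2Cc2ccc(O[Si](C)(C)C(C)(C)C)cc2)c1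
F3 | step 6 | 3-[2-(2,6-bis{4-[(tert-butyldimethylsilyl)oxy]benzyl}-3-[(tert-butyldimethylsilyl)oxy]phenyl)ethyl]-5-methoxyphenol | COc1cc(O)cc(CCc2c(Cc3ccc(O[Si](C)(C)C(C)(C)C)cc3)ccc(O[Si](C)(C)C(C)(C)C)c2Cc2ccc(O[Si](C)(C)C(C)(C)C)cc2)c1
F4 | step 4 | 2,2′-{4-(benzyloxy)-2-[(E)-2-(3-methoxyphenyl)ethenyl]-1,3-phenylene}bis(4,4,5,5-tetramethyl-1,3,2-dioxaborolane) | COc1cccc(/C=C/c2c(B3OC(C)(C)C(C)(C)O3)ccc(OCc3ccccc3)c2B2OC(C)(C)C(C)(C)O2)c1
F5 | step 2 | lithium [3-(benzyloxy)-2,6-dibromophenyl]di-tert-butylzincate | [Li+].CC(C)(C)[Zn-](c1c(Br)ccc(OCc2ccccc2)c1Br)C(C)(C)C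
F6 | step 2 | 1-(benzyloxy)-2,4-dibromo-3-iodobenzene | Brc1ccc(OCc2ccccc2)c(Br)c1I
F7 | step 2 | 1-(benzyloxy)-2,4-dibromo-3-[(3-methoxyphenyl)ethynyl]benzene | COc1cccc(C#Cc2c(Br)ccc(OCc3ccccc3)c2Br)c1
F8 | step 2 | 1-(benzyloxy)-2,4-bis[4-(benzyloxy)benzyl]-3-[(3-methoxyphenyl)ethynyl]benzene | COc1cccc(C#Cc2c(Cc3ccc(OCc4ccccc4)cc3)ccc(OCc3ccccc3)c2Cc2ccc(OCc3ccccc3)cc2)c1
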